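The 19-membered ring is disconnected at the aryl–CH2 bond that joins the para-phenylene ether ring (ring D) to the ethylene bridge leading to the monophenol ring (ring A). In ring A the carbon bearing OH is para to the carbon bearing this CH2CH2 bridge, so the two bridge carbons can be stored as a spirocyclopropane on a cyclohexadienone. Acid converts that dienone into a hydroxy-phenonium ion; C-4 of a terminal phenoxy ring captures it, which closes the macrocycle and regenerates the ring A phenol in one operation. The precursor is an open-chain 5-aryloxyspiro[2.5]octa-4,7-dien-6-one whose catechol ring is switched off as its bis-mesylate.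

Key step: step 13

Assumption: the target has no stereocentre and no configurationally stable axis or plane, so the compound as drawn is achiral and no enantiocontrol is needed.

Ring labels: A = monophenol ring, B = meta-phenylene ether ring, C = catechol ring, D = para-phenylene ether ring.

Design remark: the mesylates are kept on ring C because they are acid-stable and strongly deactivating. Both copper-mediated diaryl ether couplings are placed before any sulfonate is in the molecule, and the two fragments are joined convergently by a Wittig reaction.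

Step 1
Reactants: 1 tyrosol
Product: 2 2-bromo-4-(2-hydroxyethyl)phenol
Conditions: NBS (1.0 equiv), p-TsOH·H2O (10 mol %), MeOH, 0 °C → rt
Reagents that add atoms: N-bromosuccinimide, O=C1CCC(=O)N1Br
Why: Electrophilic aromatic bromination; the OH directs ortho and the para position is blocked by the side chain, so one equivalent of NBS should give the mono-ortho-bromide.

Step 2
Reactants: 2 2-bromo-4-(2-hydroxyethyl)phenol
Product: 3 1-(benzyloxy)-4-[2-(benzyloxy)ethyl]-2-bromobenzene
Conditions: NaH (2.5 equiv), BnBr (2.3 equiv), TBAI (cat.), THF/DMF, 0 °C → rt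
Reagents that add atoms: benzyl bromide, BrCc1ccccc1
Why: Williamson etherification of the phenoxide and the primary alkoxide in one operation; benzyl is chosen because both ethers should fall later in the hydrogenation that saturates the stilbene.

Step 3
Reactants: 3 1-(benzyloxy)-4-[2-(benzyloxy)ethyl]-2-bromobenzene; 4 3-hydroxybenzyl alcohol
Product: 5 (3-{2-(benzyloxy)-5-[2-(benzyloxy)ethyl]phenoxy}phenyl)methanol
Conditions: CuI (10 mol %), N,N-dimethylglycine·HCl (30 mol %), Cs2CO3 (2 equiv), 1,4-dioxane, 100 °C, Ar
Reagents that add atoms: none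
Why: Ullmann-type Cu(I)/amino acid diaryl ether coupling; carbonate ionises only the phenol of 4, so the benzylic alcohol should stay untouched, and the coupling is run before any sulfonate is present.

Step 4
Reactants: 5 (3-{2-(benzyloxy)-5-[2-(benzyloxy)ethyl]phenoxy}phenyl)methanol
Product: 6 1-(benzyloxy)-4-[2-(benzyloxy)ethyl]-2-[3-(bromomethyl)phenoxy]benzene
Conditions: CBr4, PPh3, CH2Cl2, 0 °C
Reagents that add atoms: carbon tetrabromide, BrC(Br)(Br)Br
Why: Appel reaction of the benzylic alcohol under neutral conditions that should spare both benzyl ethers.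

Step 5
Reactants: 6 1-(benzyloxy)-4-[2-(benzyloxy)ethyl]-2-[3-(bromomethyl)phenoxy]benzene
Product: 7 (3-{2-(benzyloxy)-5-[2-(benzyloxy)ethyl]phenoxy}benzyl)triphenylphosphonium bromide
Conditions: PPh3, toluene, 90 °C
Reagents that add atoms: triphenylphosphine, c1ccc(cc1)P(c1ccccc1)c1ccccc1
Why: SN2 quaternisation of triphenylphosphine by the benzylic bromide; the salt should precipitate from toluene.

Step 6
Reactants: 8 3-bromo-4,5-dimethoxybenzaldehyde; 9 phenol
Product: 10 3,4-dimethoxy-5-phenoxybenzaldehyde
Conditions: CuI (10 mol %), N,N-dimethylglycine·HCl (30 mol %), Cs2CO3 (2 equiv), 1,4-dioxane, 100 °C, Ar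
Reagents that add atoms: none
Why: Ullmann-type diaryl ether coupling; the fully O-methylated bromide avoids a free ortho-phenoxide on the electrophile, and the non-enolisable aldehyde tolerates carbonate.

Step 7
Reactants: 10 3,4-dimethoxy-5-phenoxybenzaldehyde
Product: 11 3,4-dihydroxy-5-phenoxybenzaldehyde
Conditions: BBr3 (3.5 equiv), CH2Cl2, −78 °C → rt; H2O
Reagents that add atoms: none
Why: Lewis-acid cleavage of both aryl methyl ethers by BBr3; the diaryl ether is not cleaved and the aldehyde is returned on aqueous work-up.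

Step 8
Reactants: 11 3,4-dihydroxy-5-phenoxybenzaldehyde
Product: 12 5-formyl-3-phenoxy-1,2-phenylene dimethanesulfonate
Conditions: MsCl (2.5 equiv), Et3N, CH2Cl2, 0 °C
Reagents that add atoms: methanesulfonyl chloride, CS(=O)(=O)Cl
Why: O-sulfonylation of both phenols; aryl mesylates are acid-stable, electron-withdrawing, and should survive ylide, hydrogenation and Appel conditions.

Step 9
Reactants: 7 (3-{2-(benzyloxy)-5-[2-(benzyloxy)ethyl]phenoxy}benzyl)triphenylphosphonium bromide; 12 5-formyl-3-phenoxy-1,2-phenylene dimethanesulfonate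
Product: 14 5-[2-(3-{2-(benzyloxy)-5-[2-(benzyloxy)ethyl]phenoxy}phenyl)ethenyl]-3-phenoxy-1,2-phenylene dimethanesulfonate (E/Z mixture), via phosphonium ylide 13 (not isolated)
Conditions: NaHMDS (1.0 equiv), THF, 0 °C; then 12, −78 °C → rt
Reagents that add atoms: none
Why: Wittig olefination with a semi-stabilised benzylic ylide pre-formed with one equivalent of base, so the mesylates never meet free amide base; the alkene geometry is irrelevant because the double bond is hydrogenated next.

Step 10
Reactants: 14 5-[2-(3-{2-(benzyloxy)-5-[2-(benzyloxy)ethyl]phenoxy}phenyl)ethenyl]-3-phenoxy-1,2-phenylene dimethanesulfonate (E/Z mixture)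
Product: 15 5-(2-{3-[2-hydroxy-5-(2-hydroxyethyl)phenoxy]phenyl}ethyl)-3-phenoxy-1,2-phenylene dimethanesulfonate
Conditions: H2 (1–3 bar), Pd(OH)2/C, EtOAc/EtOH, rt
Reagents that add atoms: none
Why: Catalytic hydrogenation should saturate the stilbene and hydrogenolyse both benzyl ethers in one operation, while aryl mesylates and diaryl ethers are inert to Pd/H2.

Step 11
Reactants: 15 5-(2-{3-[2-hydroxy-5-(2-hydroxyethyl)phenoxy]phenyl}ethyl)-3-phenoxy-1,2-phenylene dimethanesulfonate
Product: 16 5-(2-{3-[5-(2-bromoethyl)-2-hydroxyphenoxy]phenyl}ethyl)-3-phenoxy-1,2-phenylene dimethanesulfonate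
Conditions: CBr4, PPh3, CH2Cl2, 0 °C
Reagents that add atoms: carbon tetrabromide, BrC(Br)(Br)Br
Why: Appel reaction, selective for the primary alcohol because the phenolic C–O bond at an sp2 carbon cannot be substituted.

Step 12
Reactants: 16 5-(2-{3-[5-(2-bromoethyl)-2-hydroxyphenoxy]phenyl}ethyl)-3-phenoxy-1,2-phenylene dimethanesulfonate
Product: 17 5-(2-{3-[(6-oxospiro[2.5]octa-4,7-dien-5-yl)oxy]phenyl}ethyl)-3-phenoxy-1,2-phenylene dimethanesulfonate
Conditions: KOt-Bu (1.0 equiv), t-BuOH/Et2O, 0 °C → rt; filtration through basic alumina, solvent exchange to CH2Cl2 below 20 °C, used at once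
Reagents that add atoms: none
Why: Base-induced Ar1-3 spirocyclisation, in which the phenoxide alkylates through its para carbon (3-exo-tet), is the established entry to spiro[2.5]octa-4,7-dien-6-ones from 4-(2-bromoethyl)phenols; exactly one equivalent of base should leave the mesylates alone.

Step 13
Reactants: 17 5-(2-{3-[(6-oxospiro[2.5]octa-4,7-dien-5-yl)oxy]phenyl}ethyl)-3-phenoxy-1,2-phenylene dimethanesulfonate
Product: 18 macrocyclic phenol bis-mesylate (the target skeleton with both ring C hydroxyls as methanesulfonates)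
Conditions: Tf2NH (10 mol %), CH2Cl2, 4 Å MS, −20 °C → rt; 17 added by syringe pump (final 1 mM)
Reagents that add atoms: none
Why: Proposed new method: Tf2NH protonates the dienone oxygen to give a 4-hydroxyphenonium ion whose two cyclopropane CH2 groups are equivalent; C-4 of the terminal phenoxy ring (ring D) attacks one of them from the backside, the CH2–C(spiro) bond breaks, and loss of the arenium proton delivers the aryl–CH2 bond, rearomatises ring A to the free phenol and returns the acid. The closest known reaction types are the acid-promoted opening of spiro[2.5]octa-4,7-dien-6-ones at CH2 by external nucleophiles and Friedel–Crafts alkylation of arenes by 2-arylethyl electrophiles through phenonium ions. The one new ring, the 19-membered macrocycle, closes in an endo sense at a tetrahedral carbon: the breaking bond lies inside the forming ring, since the spiro carbon stays in the macrocycle through the second CH2, and the large ring allows the near-collinear approach this needs. No stereocentre is created. The step needs para attack by ring D in preference to all other arene positions and to intermolecular capture: the catechol ring C is deactivated by its two mesylates, ring B could only close bridged rings of eight to ten members that are too strained, the ortho positions of ring D are more hindered, and syringe-pump addition into a non-nucleophilic medium keeps the stationary concentration of the cation low. Release of cyclopropane strain and the gain of aromaticity in ring A should drive the closure.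

Step 14
Reactants: 18 macrocyclic phenol bis-mesylate
Product: 19 target triol CNP0495401.0
Conditions: KOH (2 M aq, excess), MeOH, 65 °C, degassed, Ar; then 1 M HCl
Reagents that add atoms: none
Why: Alkaline hydrolysis of the two aryl methanesulfonates (hydroxide attacks sulfur, phenoxide leaves), run oxygen-free so the catecholate is not oxidised before acidification.

Compound list
1 | tyrosol, 4-(2-hydroxyethyl)phenol | OCCc1ccc(O)cc1 | starting material
2 | 2-bromo-4-(2-hydroxyethyl)phenol | OCCc1ccc(O)c(Br)c1 | intermediate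
3 | 1-(benzyloxy)-4-[2-(benzyloxy)ethyl]-2-bromobenzene | Brc1cc(CCOCc2ccccc2)ccc1OCc1ccccc1 | intermediate
4 | 3-hydroxybenzyl alcohol, 3-(hydroxymethyl)phenol | OCc1cccc(O)c1 | starting material
5 | (3-{2-(benzyloxy)-5-[2-(benzyloxy)ethyl]phenoxy}phenyl)methanol | OCc1cccc(Oc2cc(CCOCc3ccccc3)ccc2OCc2ccccc2)c1 | intermediate
6 | 1-(benzyloxy)-4-[2-(benzyloxy)ethyl]-2-[3-(bromomethyl)phenoxy]benzene | BrCc1cccc(Oc2cc(CCOCc3ccccc3)ccc2OCc2ccccc2)c1 | intermediate
7 | (3-{2-(benzyloxy)-5-[2-(benzyloxy)ethyl]phenoxy}benzyl)triphenylphosphonium bromide | [Br-].c1ccc(cc1)[P+](Cc1cccc(Oc2cc(CCOCc3ccccc3)ccc2OCc2ccccc2)c1)(c1ccccc1)c1ccccc1 | intermediate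
8 | 3-bromo-4,5-dimethoxybenzaldehyde | COc1cc(C=O)cc(Br)c1OC | starting material
9 | phenol | Oc1ccccc1 | starting material
10 | 3,4-dimethoxy-5-phenoxybenzaldehyde | COc1cc(C=O)cc(Oc2ccccc2)c1OC | intermediate
11 | 3,4-dihydroxy-5-phenoxybenzaldehyde | O=Cc1cc(O)c(O)c(Oc2ccccc2)c1 | intermediate
12 | 5-formyl-3-phenoxy-1,2-phenylene dimethanesulfonate | O=Cc1cc(OS(C)(=O)=O)c(OS(C)(=O)=O)c(Oc2ccccc2)c1 | intermediate
13 | phosphonium ylide of 7, (3-{2-(benzyloxy)-5-[2-(benzyloxy)ethyl]phenoxy}benzylidene)triphenylphosphorane | C(=P(c1ccccc1)(c1ccccc1)c1ccccc1)c1cccc(Oc2cc(CCOCc3ccccc3)ccc2OCc2ccccc2)c1 | intermediate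
14 | 5-[2-(3-{2-(benzyloxy)-5-[2-(benzyloxy)ethyl]phenoxy}phenyl)ethenyl]-3-phenoxy-1,2-phenylene dimethanesulfonate (E/Z mixture, geometry not defined) | CS(=O)(=O)Oc1cc(C=Cc2cccc(Oc3cc(CCOCc4ccccc4)ccc3OCc3ccccc3)c2)cc(Oc2ccccc2)c1OS(C)(=O)=O | intermediate
15 | 5-(2-{3-[2-hydroxy-5-(2-hydroxyethyl)phenoxy]phenyl}ethyl)-3-phenoxy-1,2-phenylene dimethanesulfonate | OCCc1ccc(O)c(Oc2cccc(CCc3cc(OS(C)(=O)=O)c(OS(C)(=O)=O)c(Oc4ccccc4)c3)c2)c1 | intermediate
16 | 5-(2-{3-[5-(2-bromoethyl)-2-hydroxyphenoxy]phenyl}ethyl)-3-phenoxy-1,2-phenylene dimethanesulfonate | BrCCc1ccc(O)c(Oc2cccc(CCc3cc(OS(C)(=O)=O)c(OS(C)(=O)=O)c(Oc4ccccc4)c3)c2)c1 | intermediate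
17 | 5-(2-{3-[(6-oxospiro[2.5]octa-4,7-dien-5-yl)oxy]phenyl}ethyl)-3-phenoxy-1,2-phenylene dimethanesulfonate | O=C1C=CC2(CC2)C=C1Oc1cccc(CCc2cc(OS(C)(=O)=O)c(OS(C)(=O)=O)c(Oc3ccccc3)c2)c1 | intermediate
18 | macrocyclic phenol bis-mesylate (19-membered ring; ring C hydroxyls as methanesulfonates) | Oc1ccc2cc1Oc1cccc(c1)CCc1cc(OS(C)(=O)=O)c(OS(C)(=O)=O)c(c1)Oc1ccc(cc1)CC2 | intermediate
19 | target macrocyclic bis(bibenzyl) triol CNP0495401.0 | Oc1ccc2cc1Oc1cccc(c1)CCc1cc(O)c(O)c(c1)Oc1ccc(cc1)CC2 | target

Total step count: 14. Longest linear sequence: 11 steps (steps 1–5, then 9–14, from tyrosol).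

Steps most likely to fail

Step 13. The phenonium ion may be intercepted by other nucleophiles: a second molecule (oligomerisation), adventitious water, or an ortho position of ring D. The fallback uses known chemistry, sets out from 15 and comes back at 19. The phenol of 15 would be mesylated selectively under carbonate conditions (MsCl, K2CO3, acetone, 0 °C) to give the tris-mesylate alcohol F1. The primary alcohol would be oxidised (TEMPO cat., PhI(OAc)2, MeCN/H2O) to the arylacetic acid F2. Oxalyl chloride with catalytic DMF would give the acid chloride F3, not isolated. Slow addition of F3 to SnCl4 or AlCl3 in CH2Cl2 at high dilution should close the ring by intramolecular Friedel–Crafts acylation at C-4 of ring D, giving the macrocyclic ketone F4. Ionic hydrogenation (Et3SiH, TFA) would reduce the diaryl-activated ketone to the macrocyclic tris-mesylate F5. Hydrolysis as in step 14 would then give 19.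

Step 12. The spirodienone may be lost during filtration and solvent exchange through oligomerisation or solvolysis. The fallback sets out from 16 and comes back at 18 without handling the dienone. Bromide 16 would be added slowly to AgNTf2 (1.1 equiv) in CH2Cl2 at high dilution. Halide abstraction assisted by the para-hydroxyphenyl ring should generate the same hydroxy-phenonium ion directly, and ring D should capture it to give 18. No new compound is made on this way (entry F0).

Step 3. Oxidative addition of copper to the electron-rich, ortho-alkoxy bromide may be sluggish, leaving low conversion or protodebromination. The fallback sets out from 3 and comes back at 5. Bromine–lithium exchange (n-BuLi, THF, −78 °C), trapping with B(OMe)3 and acidic hydrolysis would give 2-(benzyloxy)-5-[2-(benzyloxy)ethyl]phenylboronic acid F6. Chan–Lam coupling of F6 with 4 (Cu(OAc)2, pyridine, 4 Å MS, CH2Cl2, air, rt) should give 5 at room temperature through the phenol only.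

Further compounds
F1 | step 13 | 4-(2-hydroxyethyl)-2-{3-[2-(3,4-bis(methylsulfonyloxy)-5-phenoxyphenyl)ethyl]phenoxy}phenyl methanesulfonate | OCCc1ccc(OS(C)(=O)=O)c(Oc2cccc(CCc3cc(OS(C)(=O)=O)c(OS(C)(=O)=O)c(Oc4ccccc4)c3)c2)c1
F2 | step 13 | [4-(methylsulfonyloxy)-3-{3-[2-(3,4-bis(methylsulfonyloxy)-5-phenoxyphenyl)ethyl]phenoxy}phenyl]acetic acid | OC(=O)Cc1ccc(OS(C)(=O)=O)c(Oc2cccc(CCc3cc(OS(C)(=O)=O)c(OS(C)(=O)=O)c(Oc4ccccc4)c3)c2)c1
F3 | step 13 | acid chloride of F2 | ClC(=O)Cc1ccc(OS(C)(=O)=O)c(Oc2cccc(CCc3cc(OS(C)(=O)=O)c(OS(C)(=O)=O)c(Oc4ccccc4)c3)c2)c1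
F4 | step 13 | macrocyclic tris-mesylate ketone (C=O on the bridge carbon attached to ring D) | CS(=O)(=O)Oc1ccc2cc1Oc1cccc(c1)CCc1cc(OS(C)(=O)=O)c(OS(C)(=O)=O)c(c1)Oc1ccc(cc1)C(=O)C2
F5 | step 13 | macrocyclic tris-mesylate (target with all three hydroxyls as methanesulfonates) | CS(=O)(=O)Oc1ccc2cc1Oc1cccc(c1)CCc1cc(OS(C)(=O)=O)c(OS(C)(=O)=O)c(c1)Oc1ccc(cc1)CC2
F0 | step 12 | none | none
F6 | step 3 | 2-(benzyloxy)-5-[2-(benzyloxy)ethyl]phenylboronic acid | OB(O)c1cc(CCOCc2ccccc2)ccc1OCc1ccccc1
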